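(The earlier runs and the new flask are simulated for an exercise; scatter was added.)

**Bench handover.** For the next 30 h, the weekday flasks below stand closed and stirred, with starting material charged from 0.080 M to 1.2 M and gas phase held at 25 mM. None of it is in solution at the start.

| setting | elm | oak | Wednesday's | Monday's | Friday's | Tuesday's | Thursday's |
|---|---|---|---|---|---|---|---|
| starting material | 0.10 M | 1.3 M | 0.080 M | 0.15 M | 0.30 M | 0.60 M | 1.2 M |
| gas phase | 25 mM (held) | 25 mM (held) | 25 mM (held) | 25 mM (held) | 25 mM (held) | 25 mM (held) | 25 mM (held) |
| remark | run made earlier | run made earlier |  |  |  |  |  |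
| time |  |  | 30 h | 30 h | 30 h | 30 h | 30 h |

| run | time / h | target / % |
|---|---|---|
| elm | 4.00 | 5 |
| elm | 8.00 | 10 |
| elm | 10.0 | 12 |
| elm | 15.0 | 11 |
| elm | 20.0 | 18 |
| oak | 1.33 | 0 |
| oak | 4.00 | 3 |
| oak | 8.00 | 6 |
| oak | 12.0 | 10 |
| oak | 15.0 | 8 |
| oak | 20.0 | 11 |

(scatter of a reading: 1.5 percentage points)

- the numbers in the tables scatter with a standard deviation of 1.5 percentage points
- at the start none of the gas phase is in solution
- "hardly changes" means that all values lie within two and a half points (for a concentration: within two and a half percent of the largest)

- [target] at the end for Wednesday's, Monday's, Friday's, Tuesday's, Thursday's, in this order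
- the shape of the row from first to last (rises all the way / falls all the way / hardly changes / falls, then rises / rises, then falls)

**Reading the pace.** Divide the sum of each run's readings by the sum of its times. This gives a pseudo-first-order pace p, the fraction of the charge turned to target per hour: 0.00982 h⁻¹ for elm and 0.00630 h⁻¹ for oak. So oak reads slower than elm. My reading is that a heavier charge pulls dissolved gas below saturation, with dissolved gas at a fraction g = C/(C + [starting material]) of 25 mM. The two paces then give the draw-down charge C = 2.04 M, the concentration of starting material at which g stands at half. C is a reading and carries the tables' scatter.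

**Your flasks.** Thursday's g at the charge should be 0.630, a modest drop against a charge 15.0 times Wednesday's. With p scaled by g and first-order depletion, I expect target at 0.0206 M in Wednesday's and 0.212 M in Thursday's. Leave the gas phase and the stirring as they are, since C was read under them.

**The forecast.** Reading the slowdown as what you would expect if “dissolved gas is drawn down by faster consumption at high loading”, the forecast gives 0.0196 M to 0.206 M, rises all the way, a little below my reckoning.

**The result.** The row reads 0.0183 M, 0.0336 M, 0.0645 M, 0.119 M, 0.205 M: rises all the way.

    gas phase ⇌ dissolved gas, rate k1*(csat - [dissolved gas]) (kL = 0.0170 min⁻¹)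
    starting material + dissolved gas → target (k = 0.00700 M⁻¹ min⁻¹)
    target ⇌ isomer of the product (K = 4.60, k = 1.30 × 10⁻⁴ min⁻¹)

**Gas reckoned.** Thursday's target stands at 0.205 M partly because gas phase enters solution at a finite pace and partly because of the hour of the reading. With instant passage it gives 0.288 M, and read ten times later, 0.381 M. With the starting material remaining in Thursday's at 15.0 h, C puts dissolved gas at 0.0163 M, and the flask holds 0.0173 M. For Tuesday's at 15.0 h, C gives 0.0198 M, and the flask holds 0.0205 M.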